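## Retrosynthetic overview

1. The target is reached from a 7‑O‑TES/9‑O‑TBS macrolactone by late senecioylation of the C8 hydroxyl and fluoride desilylation.
2. Ring B (the α‑methylene‑γ‑lactone, formed second) comes from TEMPO/PhI(OAc)2 oxidative lactonisation of a C12 allylic alcohol onto the C6 hydroxyl.
3. Ring A (the ten‑membered carbocycle, formed first) is closed at C5–C6 by an intramolecular Nozaki–Hiyama–Kishi reaction of an E‑alkenyl iodide with a quaternary α‑silyloxy aldehyde unmasked from a dithiane.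
4. The acyclic precursor is built by a Z‑selective Wittig reaction of an α‑silyloxy methyl ketone (C1=C10) and two chelation‑controlled Grignard additions that relay C8 to C9 and then to C7.
5. C8, the first stereocentre, comes from lipase desymmetrisation of prochiral 2‑O‑PMB‑glycerol diacetate.

Convention: locants C1–C15 are the germacrane locants of the target (C6 lactone carbinol, C7 tertiary carbinol, C8 ester carbinol, C9 free carbinol, C11–C13 methylene‑lactone unit).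

Assumption: Burkholderia cepacia lipase shows towards diacetate 4 the enantiotopic preference recorded for the 2‑O‑benzyl analogue, so that hydrolysis stops at the (R)‑monoacetate 5.

## Route

Step 1
Reactants: 1 2-phenyl-1,3-dioxan-5-ol
Product: 2 5-[(4-methoxybenzyl)oxy]-2-phenyl-1,3-dioxane
Conditions: NaH, PMBCl, Bu4NI (cat.), THF/DMF, 0 °C → rt
Reagents that add atoms: 4-methoxybenzyl chloride COc1ccc(CCl)cc1
Why: Williamson etherification of the only free hydroxyl while the benzylidene acetal masks both primary positions; no stereocentre is formed.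

Step 2
Reactants: 2 5-[(4-methoxybenzyl)oxy]-2-phenyl-1,3-dioxane
Product: 3 2-[(4-methoxybenzyl)oxy]propane-1,3-diol
Conditions: TsOH·H2O (cat.), MeOH, rt
Reagents that add atoms: none
Why: Acid‑catalysed transacetalisation releases the prochiral 1,3‑diol and leaves the PMB ether intact.

Step 3
Reactants: 3 2-[(4-methoxybenzyl)oxy]propane-1,3-diol
Product: 4 2-[(4-methoxybenzyl)oxy]propane-1,3-diyl diacetate
Conditions: Ac2O, pyridine, DMAP (cat.), CH2Cl2, 0 °C → rt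
Reagents that add atoms: acetic anhydride CC(=O)OC(C)=O
Why: Exhaustive DMAP‑catalysed acetylation gives the prochiral diester that the enzyme can differentiate.

Step 4
Reactants: 4 2-[(4-methoxybenzyl)oxy]propane-1,3-diyl diacetate
Product: 5 (R)-3-hydroxy-2-[(4-methoxybenzyl)oxy]propyl acetate
Conditions: Burkholderia cepacia lipase (Amano PS), 0.5 M KH2PO4/K2HPO4 buffer pH 7.0, i-Pr2O (10 vol %), 25 °C, stop just past 1 equiv of hydrolysis
Reagents that add atoms: none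
Why: Lipase‑catalysed enantiotopos‑selective hydrolysis (desymmetrisation of a prochiral diester) removes one of the two enantiotopic acetates and so creates C8 as the R centre, and slight over‑hydrolysis consumes the minor enantiomer faster and raises the ee.

Step 5
Reactants: 5 (R)-3-hydroxy-2-[(4-methoxybenzyl)oxy]propyl acetate
Product: 6 (R)-2-[(4-methoxybenzyl)oxy]-3-(trityloxy)propyl acetate
Conditions: TrCl, pyridine, DMAP (cat.), CH2Cl2, 0 °C → rt
Reagents that add atoms: trityl chloride ClC(c1ccccc1)(c1ccccc1)c1ccccc1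
Why: Tritylation of the primary alcohol under weakly basic conditions avoids the 1,3‑acetyl shift that would racemise 5 and installs a bulky, non‑migrating, non‑chelating group on the future C7 oxygen.

Step 6
Reactants: 6 (R)-2-[(4-methoxybenzyl)oxy]-3-(trityloxy)propyl acetate
Product: 7 (S)-2-[(4-methoxybenzyl)oxy]-3-(trityloxy)propan-1-ol
Conditions: K2CO3 (0.2 equiv), MeOH, 0 °C → rt
Reagents that add atoms: none
Why: Zemplén‑type methanolysis frees the future C9 hydroxyl, and because a trityl ether cannot migrate the C8 centre is untouched (the descriptor changes only through CIP priorities).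

Step 7
Reactants: 7 (S)-2-[(4-methoxybenzyl)oxy]-3-(trityloxy)propan-1-ol
Product: 8 (R)-2-[(4-methoxybenzyl)oxy]-3-(trityloxy)propanal
Conditions: Dess–Martin periodinane, pyridine, CH2Cl2, 0 °C → rt, used crude
Reagents that add atoms: none
Why: Dess–Martin oxidation is neutral and fast, so the α‑alkoxy aldehyde is obtained without epimerisation at C8.

Step 8
Reactants: 8 (R)-2-[(4-methoxybenzyl)oxy]-3-(trityloxy)propanal; 9 isopropenylmagnesium bromide
Product: 10 (3R,4R)-4-[(4-methoxybenzyl)oxy]-2-methyl-5-(trityloxy)pent-1-en-3-ol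
Conditions: MgBr2·OEt2, CH2Cl2, −78 °C; then 9 (THF solution), −78 °C; aqueous work-up
Reagents that add atoms: none
Why: Cram‑chelate‑controlled Grignard addition, in which magnesium bridges the aldehyde oxygen and the PMB ether oxygen and the isopropenyl group enters on the face away from the CH2OTr arm, sets C9 syn to C8.

Step 9
Reactants: 10 (3R,4R)-4-[(4-methoxybenzyl)oxy]-2-methyl-5-(trityloxy)pent-1-en-3-ol
Product: 11 tert-butyl{[(3R,4R)-4-[(4-methoxybenzyl)oxy]-2-methyl-5-(trityloxy)pent-1-en-3-yl]oxy}dimethylsilane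
Conditions: TBSOTf, 2,6-lutidine, CH2Cl2, −78 → 0 °C
Reagents that add atoms: tert-butyldimethylsilyl triflate CC(C)(C)[Si](C)(C)OS(=O)(=O)C(F)(F)F
Why: Silyl triflate silylation of the hindered secondary alcohol leaves O9 (silyl) and O8 (PMB) permanently differentiated.

Step 10
Reactants: 11 tert-butyl{[(3R,4R)-4-[(4-methoxybenzyl)oxy]-2-methyl-5-(trityloxy)pent-1-en-3-yl]oxy}dimethylsilane
Product: 13 (3S,4R)-3-[(tert-butyldimethylsilyl)oxy]-4-[(4-methoxybenzyl)oxy]-5-(trityloxy)pentan-2-one, via ozonide 12 (not isolated)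
Conditions: O3, CH2Cl2, −78 °C (Sudan Red 7B end point); then PPh3, −78 °C → rt
Reagents that add atoms: ozone [O-][O+]=O
Why: Ozonolysis with reductive work‑up cleaves the only alkene to the C10 methyl ketone, the arenes reacting far more slowly when the end point is respected.

Step 11
Reactants: 14 pent-4-yn-1-ol
Product: 16 (E)-5-iodo-4-methylpent-4-en-1-ol, via alkenylalane 15 (not isolated)
Conditions: AlMe3 (3 equiv), Cp2ZrCl2 (0.25 equiv), CH2Cl2, 0 °C → rt; then I2, THF, −30 → 0 °C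
Reagents that add atoms: trimethylaluminium C[Al](C)C; iodine II
Why: Negishi zirconium‑catalysed carboalumination adds methyl and aluminium syn across the terminal alkyne and iodinolysis proceeds with retention, which fixes the E geometry of the future C4=C5 bond.

Step 12
Reactants: 16 (E)-5-iodo-4-methylpent-4-en-1-ol
Product: 17 (E)-1,5-diiodo-2-methylpent-1-ene
Conditions: I2, PPh3, imidazole, CH2Cl2, 0 °C → rt
Reagents that add atoms: iodine II
Why: Appel iodination converts the primary alcohol into the alkyl iodide without touching the alkenyl iodide.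

Step 13
Reactants: 17 (E)-1,5-diiodo-2-methylpent-1-ene
Product: 18 [(E)-5-iodo-4-methylpent-4-en-1-yl]triphenylphosphonium iodide
Conditions: PPh3, MeCN, 85 °C, 24 h
Reagents that add atoms: triphenylphosphine c1ccc(cc1)P(c1ccccc1)c1ccccc1
Why: SN2 quaternisation occurs only at the primary alkyl iodide because the alkenyl iodide is inert to phosphine.

Step 14
Reactants: 18 [(E)-5-iodo-4-methylpent-4-en-1-yl]triphenylphosphonium iodide; 13 (3S,4R)-3-[(tert-butyldimethylsilyl)oxy]-4-[(4-methoxybenzyl)oxy]-5-(trityloxy)pentan-2-one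
Product: 20 (1E,5Z,7R,8R)-7-[(tert-butyldimethylsilyl)oxy]-1-iodo-8-[(4-methoxybenzyl)oxy]-2,6-dimethyl-9-(trityloxy)nona-1,5-diene, via phosphorus ylide 19 (not isolated)
Conditions: 18 (1.3 equiv), NaN(SiMe3)2 (1.25 equiv), THF, −78 → 0 °C; then 13, −78 °C → rt
Reagents that add atoms: none
Why: Wittig olefination of an α‑oxygenated methyl ketone with a non‑stabilised ylide places the ylide chain cis to the carbinol carbon (Still‑type Z selectivity), giving the Z C1=C10 bond while the alkenyl iodide survives the amide base.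

Step 15
Reactants: 20 (1E,5Z,7R,8R)-7-[(tert-butyldimethylsilyl)oxy]-1-iodo-8-[(4-methoxybenzyl)oxy]-2,6-dimethyl-9-(trityloxy)nona-1,5-diene
Product: 21 (2R,3R,4Z,8E)-3-[(tert-butyldimethylsilyl)oxy]-9-iodo-2-[(4-methoxybenzyl)oxy]-4,8-dimethylnona-4,8-dien-1-ol
Conditions: CSA (0.1 equiv), MeOH/CH2Cl2 (1:1), 0 °C → rt
Reagents that add atoms: none
Why: Acid‑catalysed solvolysis through the trityl cation frees the C7 hydroxyl far faster than the hindered secondary TBS ether or the PMB ether can react.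

Step 16
Reactants: 21 (2R,3R,4Z,8E)-3-[(tert-butyldimethylsilyl)oxy]-9-iodo-2-[(4-methoxybenzyl)oxy]-4,8-dimethylnona-4,8-dien-1-ol
Product: 22 (2S,3R,4Z,8E)-3-[(tert-butyldimethylsilyl)oxy]-9-iodo-2-[(4-methoxybenzyl)oxy]-4,8-dimethylnona-4,8-dienal
Conditions: Dess–Martin periodinane, pyridine, CH2Cl2, 0 °C, used crude
Reagents that add atoms: none
Why: Buffered Dess–Martin oxidation gives the C7 aldehyde without epimerising C8.

Step 17
Reactants: 22 (2S,3R,4Z,8E)-3-[(tert-butyldimethylsilyl)oxy]-9-iodo-2-[(4-methoxybenzyl)oxy]-4,8-dimethylnona-4,8-dienal; 23 1,3-dithiane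
Product: 25 (2R,3R,4Z,8E)-3-[(tert-butyldimethylsilyl)oxy]-1-(1,3-dithian-2-yl)-9-iodo-2-[(4-methoxybenzyl)oxy]-4,8-dimethylnona-4,8-dien-1-ol (C7 epimers), via 2-lithio-1,3-dithiane 24 (not isolated)
Conditions: 23 (1.3 equiv), n-BuLi (1.2 equiv), THF, −30 °C; then 22, −78 °C; H2O
Reagents that add atoms: none
Why: Corey–Seebach dithiane anion addition brings in C6 at the aldehyde oxidation level, the stabilised anion does not exchange with the alkenyl iodide, and the C7 configuration is irrelevant because it is oxidised next.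

Step 18
Reactants: 25 (2R,3R,4Z,8E)-3-[(tert-butyldimethylsilyl)oxy]-1-(1,3-dithian-2-yl)-9-iodo-2-[(4-methoxybenzyl)oxy]-4,8-dimethylnona-4,8-dien-1-ol (C7 epimers)
Product: 26 (2S,3R,4Z,8E)-3-[(tert-butyldimethylsilyl)oxy]-1-(1,3-dithian-2-yl)-9-iodo-2-[(4-methoxybenzyl)oxy]-4,8-dimethylnona-4,8-dien-1-one
Conditions: Dess–Martin periodinane, pyridine, CH2Cl2, 0 °C → rt
Reagents that add atoms: none
Why: Dess–Martin oxidation converts both carbinol epimers into the single 2‑acyl‑1,3‑dithiane without oxidising sulfur.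

Step 19
Reactants: 27 2-bromoprop-2-en-1-ol
Product: 28 [(2-bromoprop-2-en-1-yl)oxy]triethylsilane
Conditions: Et3SiCl, imidazole, CH2Cl2, 0 °C
Reagents that add atoms: chlorotriethylsilane CC[Si](Cl)(CC)CC
Why: Silylation of the primary allylic alcohol provides the precursor of the C11–C13 nucleophile with its C12 oxygen carrying the most labile silyl group of the route.

Step 20
Reactants: 26 (2S,3R,4Z,8E)-3-[(tert-butyldimethylsilyl)oxy]-1-(1,3-dithian-2-yl)-9-iodo-2-[(4-methoxybenzyl)oxy]-4,8-dimethylnona-4,8-dien-1-one; 28 [(2-bromoprop-2-en-1-yl)oxy]triethylsilane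
Product: 31 (3S,4S,5R,6Z,10E)-5-[(tert-butyldimethylsilyl)oxy]-3-(1,3-dithian-2-yl)-11-iodo-4-[(4-methoxybenzyl)oxy]-6,10-dimethyl-2-methylidene-1-[(triethylsilyl)oxy]undeca-6,10-dien-3-ol, via alkenyllithium 29 (not isolated), via alkenylmagnesium bromide 30 (not isolated)
Conditions: 28 (1.6 equiv), t-BuLi (3.2 equiv), Et2O, −78 °C; MgBr2·OEt2, −78 °C; then 26 + MgBr2·OEt2 in CH2Cl2, −78 → −40 °C; aqueous work-up
Reagents that add atoms: none
Why: Cram‑chelate‑controlled Grignard addition to the α‑(PMB‑oxy) ketone, with magnesium bridging the ketone oxygen and O8 and the alkenyl group entering anti to C9, sets the quaternary C7 carbinol with O7 anti to O8 as the target requires.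

Step 21
Reactants: 31 (3S,4S,5R,6Z,10E)-5-[(tert-butyldimethylsilyl)oxy]-3-(1,3-dithian-2-yl)-11-iodo-4-[(4-methoxybenzyl)oxy]-6,10-dimethyl-2-methylidene-1-[(triethylsilyl)oxy]undeca-6,10-dien-3-ol
Product: 32 (3S,4S,5R,6Z,10E)-5-[(tert-butyldimethylsilyl)oxy]-3-(1,3-dithian-2-yl)-11-iodo-4-[(4-methoxybenzyl)oxy]-6,10-dimethyl-2-methylidene-1,3-bis[(triethylsilyl)oxy]undeca-6,10-diene
Conditions: Et3SiOTf, 2,6-lutidine, CH2Cl2, −40 → 0 °C
Reagents that add atoms: triethylsilyl triflate CC[Si](CC)(CC)OS(=O)(=O)C(F)(F)F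
Why: Silyl triflate silylation caps the tertiary C7 hydroxyl so that the coming α‑oxy aldehyde cannot undergo α‑ketol rearrangement and the later DDQ step cannot form a cyclic acetal.

Step 22
Reactants: 32 (3S,4S,5R,6Z,10E)-5-[(tert-butyldimethylsilyl)oxy]-3-(1,3-dithian-2-yl)-11-iodo-4-[(4-methoxybenzyl)oxy]-6,10-dimethyl-2-methylidene-1,3-bis[(triethylsilyl)oxy]undeca-6,10-diene
Product: 33 (2S,3S,4R,5Z,9E)-4-[(tert-butyldimethylsilyl)oxy]-10-iodo-3-[(4-methoxybenzyl)oxy]-5,9-dimethyl-2-[(triethylsilyl)oxy]-2-{3-[(triethylsilyl)oxy]prop-1-en-2-yl}deca-5,9-dienal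
Conditions: MeI, CaCO3, MeCN/H2O (9:1), 40 °C
Reagents that add atoms: water O
Why: S‑alkylative hydrolysis of the dithiane (Corey–Seebach unmasking) under carbonate buffering reveals the non‑enolisable C6 aldehyde directly before ring closure.

Step 23
Reactants: 33 (2S,3S,4R,5Z,9E)-4-[(tert-butyldimethylsilyl)oxy]-10-iodo-3-[(4-methoxybenzyl)oxy]-5,9-dimethyl-2-[(triethylsilyl)oxy]-2-{3-[(triethylsilyl)oxy]prop-1-en-2-yl}deca-5,9-dienal
Product: 35 (1S,2E,6Z,8R,9S,10R)-8-[(tert-butyldimethylsilyl)oxy]-9-[(4-methoxybenzyl)oxy]-3,7-dimethyl-10-[(triethylsilyl)oxy]-10-{3-[(triethylsilyl)oxy]prop-1-en-2-yl}cyclodeca-2,6-dien-1-ol, via alkenylchromium dichloride 34 (not isolated)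
Conditions: CrCl2 (10 equiv), NiCl2 (2 mol %), DMSO/THF (3:1), 25 °C, syringe-pump addition to 0.003 M
Reagents that add atoms: none
Why: Intramolecular Nozaki–Hiyama–Kishi reaction, in which nickel activates the alkenyl iodide and divalent chromium carries it onto the aldehyde with retention of the E geometry, closes ring A and sets C6 as S because the carbonyl lies opposed to the C7–O dipole and the tether through C8 delivers C5 on the C8 side.

Step 24
Reactants: 35 (1S,2E,6Z,8R,9S,10R)-8-[(tert-butyldimethylsilyl)oxy]-9-[(4-methoxybenzyl)oxy]-3,7-dimethyl-10-[(triethylsilyl)oxy]-10-{3-[(triethylsilyl)oxy]prop-1-en-2-yl}cyclodeca-2,6-dien-1-ol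
Product: 36 (1S,2E,6Z,8R,9S,10R)-8-[(tert-butyldimethylsilyl)oxy]-10-(3-hydroxyprop-1-en-2-yl)-9-[(4-methoxybenzyl)oxy]-3,7-dimethyl-10-[(triethylsilyl)oxy]cyclodeca-2,6-dien-1-ol
Conditions: HF·pyridine, pyridine, THF, 0 °C
Reagents that add atoms: none
Why: Buffered fluoride cleaves the unhindered primary triethylsilyl ether much faster than the tertiary triethylsilyl or the secondary TBS ether.

Step 25
Reactants: 36 (1S,2E,6Z,8R,9S,10R)-8-[(tert-butyldimethylsilyl)oxy]-10-(3-hydroxyprop-1-en-2-yl)-9-[(4-methoxybenzyl)oxy]-3,7-dimethyl-10-[(triethylsilyl)oxy]cyclodeca-2,6-dien-1-ol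
Product: 39 (6S,7R,8S,9R)-9-[(tert-butyldimethylsilyl)oxy]-8-[(4-methoxybenzyl)oxy]-7-[(triethylsilyl)oxy]germacra-1(10)Z,4E,11(13)-trien-12,6-olide, via hydroxy enal 37 (not isolated), via lactol 38 (not isolated)
Conditions: TEMPO (0.2 equiv), PhI(OAc)2 (2.5 equiv), CH2Cl2, rt
Reagents that add atoms: none
Why: TEMPO/PhI(OAc)2 oxidation is selective for the primary allylic alcohol, the enal is trapped by the C6 hydroxyl as a five‑membered lactol that is oxidised on to the lactone, and only the 12,6‑olide can form because O8 is still a PMB ether.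

Step 26
Reactants: 39 (6S,7R,8S,9R)-9-[(tert-butyldimethylsilyl)oxy]-8-[(4-methoxybenzyl)oxy]-7-[(triethylsilyl)oxy]germacra-1(10)Z,4E,11(13)-trien-12,6-olide
Product: 40 (6S,7S,8S,9R)-9-[(tert-butyldimethylsilyl)oxy]-8-hydroxy-7-[(triethylsilyl)oxy]germacra-1(10)Z,4E,11(13)-trien-12,6-olide
Conditions: DDQ, CH2Cl2/aq. KH2PO4/K2HPO4 pH 7 (10:1), 0 °C
Reagents that add atoms: none
Why: Oxidative PMB cleavage by DDQ is neutral and leaves the methylene lactone, the diene and both silyl ethers untouched (the C7 descriptor changes only through CIP priorities).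

Step 27
Reactants: 40 (6S,7S,8S,9R)-9-[(tert-butyldimethylsilyl)oxy]-8-hydroxy-7-[(triethylsilyl)oxy]germacra-1(10)Z,4E,11(13)-trien-12,6-olide; 41 3-methylbut-2-enoyl chloride
Product: 42 (6S,7R,8S,9R)-9-[(tert-butyldimethylsilyl)oxy]-8-[(3-methylbut-2-enoyl)oxy]-7-[(triethylsilyl)oxy]germacra-1(10)Z,4E,11(13)-trien-12,6-olide
Conditions: 41, pyridine, DMAP (cat.), CH2Cl2, 0 °C → rt
Reagents that add atoms: none
Why: DMAP‑catalysed acylation meets a single free hydroxyl, so the senecioate can only go to O8, and the weak base avoids deconjugation of the acyl group and translactonisation.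

Step 28
Reactants: 42 (6S,7R,8S,9R)-9-[(tert-butyldimethylsilyl)oxy]-8-[(3-methylbut-2-enoyl)oxy]-7-[(triethylsilyl)oxy]germacra-1(10)Z,4E,11(13)-trien-12,6-olide
Product: 43 (6S,7R,8S,9R)-7,9-dihydroxy-8-[(3-methylbut-2-enoyl)oxy]germacra-1(10)Z,4E,11(13)-trien-12,6-olide (CNP0255427.1)
Conditions: HF·pyridine (excess), pyridine, THF, 0 °C → rt
Reagents that add atoms: none
Why: Fluoride desilylation under buffered, non‑basic conditions removes both silyl ethers without O8→O9 acyl migration, conjugate addition to the methylene lactone or transannular cyclisation of the diene.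

## Compound list

1 | 2-phenyl-1,3-dioxan-5-ol (achiral, either ring diastereomer) | OC1COC(c2ccccc2)OC1 | starting material
2 | 5-[(4-methoxybenzyl)oxy]-2-phenyl-1,3-dioxane | COc1ccc(COC2COC(c3ccccc3)OC2)cc1 | intermediate
3 | 2-[(4-methoxybenzyl)oxy]propane-1,3-diol | COc1ccc(COC(CO)CO)cc1 | intermediate
4 | 2-[(4-methoxybenzyl)oxy]propane-1,3-diyl diacetate | CC(=O)OCC(COC(C)=O)OCc1ccc(OC)cc1 | intermediate
5 | (R)-3-hydroxy-2-[(4-methoxybenzyl)oxy]propyl acetate | CC(=O)OC[C@H](OCc1ccc(OC)cc1)CO | intermediate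
6 | (R)-2-[(4-methoxybenzyl)oxy]-3-(trityloxy)propyl acetate | CC(=O)OC[C@H](OCc1ccc(OC)cc1)COC(c1ccccc1)(c1ccccc1)c1ccccc1 | intermediate
7 | (S)-2-[(4-methoxybenzyl)oxy]-3-(trityloxy)propan-1-ol | OC[C@H](OCc1ccc(OC)cc1)COC(c1ccccc1)(c1ccccc1)c1ccccc1 | intermediate
8 | (R)-2-[(4-methoxybenzyl)oxy]-3-(trityloxy)propanal | O=C[C@H](OCc1ccc(OC)cc1)COC(c1ccccc1)(c1ccccc1)c1ccccc1 | intermediate
9 | isopropenylmagnesium bromide | CC(=C)[Mg]Br | starting material
10 | (3R,4R)-4-[(4-methoxybenzyl)oxy]-2-methyl-5-(trityloxy)pent-1-en-3-ol | CC(=C)[C@@H](O)[C@H](OCc1ccc(OC)cc1)COC(c1ccccc1)(c1ccccc1)c1ccccc1 | intermediate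
11 | tert-butyl{[(3R,4R)-4-[(4-methoxybenzyl)oxy]-2-methyl-5-(trityloxy)pent-1-en-3-yl]oxy}dimethylsilane | CC(=C)[C@@H](O[Si](C)(C)C(C)(C)C)[C@H](OCc1ccc(OC)cc1)COC(c1ccccc1)(c1ccccc1)c1ccccc1 | intermediate
12 | ozonide (3-methyl-1,2,4-trioxolan-3-yl compound) of 11, epimers at the trioxolane carbon (not isolated) | CC1(OCOO1)[C@@H](O[Si](C)(C)C(C)(C)C)[C@H](OCc1ccc(OC)cc1)COC(c1ccccc1)(c1ccccc1)c1ccccc1 | intermediate
13 | (3S,4R)-3-[(tert-butyldimethylsilyl)oxy]-4-[(4-methoxybenzyl)oxy]-5-(trityloxy)pentan-2-one | CC(=O)[C@@H](O[Si](C)(C)C(C)(C)C)[C@H](OCc1ccc(OC)cc1)COC(c1ccccc1)(c1ccccc1)c1ccccc1 | intermediate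
14 | pent-4-yn-1-ol | C#CCCCO | starting material
15 | (E)-alkenyldimethylalane aluminium alkoxide from carboalumination of 14 (not isolated) | C[Al](C)/C=C(\C)CCCO[Al](C)C | intermediate
16 | (E)-5-iodo-4-methylpent-4-en-1-ol | I/C=C(\C)CCCO | intermediate
17 | (E)-1,5-diiodo-2-methylpent-1-ene | I/C=C(\C)CCCI | intermediate
18 | [(E)-5-iodo-4-methylpent-4-en-1-yl]triphenylphosphonium iodide | I/C=C(\C)CCC[P+](c1ccccc1)(c1ccccc1)c1ccccc1.[I-] | intermediate
19 | [(E)-5-iodo-4-methylpent-4-en-1-ylidene]triphenylphosphorane (not isolated) | I/C=C(\C)CCC=P(c1ccccc1)(c1ccccc1)c1ccccc1 | intermediate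
20 | (1E,5Z,7R,8R)-7-[(tert-butyldimethylsilyl)oxy]-1-iodo-8-[(4-methoxybenzyl)oxy]-2,6-dimethyl-9-(trityloxy)nona-1,5-diene | I/C=C(\C)CC/C=C(/C)[C@@H](O[Si](C)(C)C(C)(C)C)[C@H](OCc1ccc(OC)cc1)COC(c1ccccc1)(c1ccccc1)c1ccccc1 | intermediate
21 | (2R,3R,4Z,8E)-3-[(tert-butyldimethylsilyl)oxy]-9-iodo-2-[(4-methoxybenzyl)oxy]-4,8-dimethylnona-4,8-dien-1-ol | I/C=C(\C)CC/C=C(/C)[C@@H](O[Si](C)(C)C(C)(C)C)[C@H](OCc1ccc(OC)cc1)CO | intermediate
22 | (2S,3R,4Z,8E)-3-[(tert-butyldimethylsilyl)oxy]-9-iodo-2-[(4-methoxybenzyl)oxy]-4,8-dimethylnona-4,8-dienal | I/C=C(\C)CC/C=C(/C)[C@@H](O[Si](C)(C)C(C)(C)C)[C@H](OCc1ccc(OC)cc1)C=O | intermediate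
23 | 1,3-dithiane | C1CSCSC1 | starting material
24 | 2-lithio-1,3-dithiane (not isolated) | [Li]C1SCCCS1 | intermediate
25 | (2R,3R,4Z,8E)-3-[(tert-butyldimethylsilyl)oxy]-1-(1,3-dithian-2-yl)-9-iodo-2-[(4-methoxybenzyl)oxy]-4,8-dimethylnona-4,8-dien-1-ol, C7 (carbinol) epimers | I/C=C(\C)CC/C=C(/C)[C@@H](O[Si](C)(C)C(C)(C)C)[C@H](OCc1ccc(OC)cc1)C(O)C1SCCCS1 | intermediate
26 | (2S,3R,4Z,8E)-3-[(tert-butyldimethylsilyl)oxy]-1-(1,3-dithian-2-yl)-9-iodo-2-[(4-methoxybenzyl)oxy]-4,8-dimethylnona-4,8-dien-1-one | I/C=C(\C)CC/C=C(/C)[C@@H](O[Si](C)(C)C(C)(C)C)[C@H](OCc1ccc(OC)cc1)C(=O)C1SCCCS1 | intermediate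
27 | 2-bromoprop-2-en-1-ol | OCC(Br)=C | starting material
28 | [(2-bromoprop-2-en-1-yl)oxy]triethylsilane | C=C(Br)CO[Si](CC)(CC)CC | intermediate
29 | {3-[(triethylsilyl)oxy]prop-1-en-2-yl}lithium (not isolated) | [Li]C(=C)CO[Si](CC)(CC)CC | intermediate
30 | {3-[(triethylsilyl)oxy]prop-1-en-2-yl}magnesium bromide (not isolated) | Br[Mg]C(=C)CO[Si](CC)(CC)CC | intermediate
31 | (3S,4S,5R,6Z,10E)-5-[(tert-butyldimethylsilyl)oxy]-3-(1,3-dithian-2-yl)-11-iodo-4-[(4-methoxybenzyl)oxy]-6,10-dimethyl-2-methylidene-1-[(triethylsilyl)oxy]undeca-6,10-dien-3-ol | I/C=C(\C)CC/C=C(/C)[C@@H](O[Si](C)(C)C(C)(C)C)[C@H](OCc1ccc(OC)cc1)[C@@](O)(C(=C)CO[Si](CC)(CC)CC)C1SCCCS1 | intermediate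
32 | (3S,4S,5R,6Z,10E)-5-[(tert-butyldimethylsilyl)oxy]-3-(1,3-dithian-2-yl)-11-iodo-4-[(4-methoxybenzyl)oxy]-6,10-dimethyl-2-methylidene-1,3-bis[(triethylsilyl)oxy]undeca-6,10-diene | I/C=C(\C)CC/C=C(/C)[C@@H](O[Si](C)(C)C(C)(C)C)[C@H](OCc1ccc(OC)cc1)[C@@](O[Si](CC)(CC)CC)(C(=C)CO[Si](CC)(CC)CC)C1SCCCS1 | intermediate
33 | (2S,3S,4R,5Z,9E)-4-[(tert-butyldimethylsilyl)oxy]-10-iodo-3-[(4-methoxybenzyl)oxy]-5,9-dimethyl-2-[(triethylsilyl)oxy]-2-{3-[(triethylsilyl)oxy]prop-1-en-2-yl}deca-5,9-dienal | I/C=C(\C)CC/C=C(/C)[C@@H](O[Si](C)(C)C(C)(C)C)[C@H](OCc1ccc(OC)cc1)[C@@](O[Si](CC)(CC)CC)(C(=C)CO[Si](CC)(CC)CC)C=O | intermediate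
34 | alkenylchromium dichloride derived from 33 (C5–Cr in place of C5–I; not isolated) | Cl[Cr](Cl)/C=C(\C)CC/C=C(/C)[C@@H](O[Si](C)(C)C(C)(C)C)[C@H](OCc1ccc(OC)cc1)[C@@](O[Si](CC)(CC)CC)(C(=C)CO[Si](CC)(CC)CC)C=O | intermediate
35 | (1S,2E,6Z,8R,9S,10R)-8-[(tert-butyldimethylsilyl)oxy]-9-[(4-methoxybenzyl)oxy]-3,7-dimethyl-10-[(triethylsilyl)oxy]-10-{3-[(triethylsilyl)oxy]prop-1-en-2-yl}cyclodeca-2,6-dien-1-ol | O[C@H]1/C=C(\C)CC/C=C(/C)[C@@H](O[Si](C)(C)C(C)(C)C)[C@H](OCc2ccc(OC)cc2)[C@@]1(O[Si](CC)(CC)CC)C(=C)CO[Si](CC)(CC)CC | intermediate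
36 | (1S,2E,6Z,8R,9S,10R)-8-[(tert-butyldimethylsilyl)oxy]-10-(3-hydroxyprop-1-en-2-yl)-9-[(4-methoxybenzyl)oxy]-3,7-dimethyl-10-[(triethylsilyl)oxy]cyclodeca-2,6-dien-1-ol | O[C@H]1/C=C(\C)CC/C=C(/C)[C@@H](O[Si](C)(C)C(C)(C)C)[C@H](OCc2ccc(OC)cc2)[C@@]1(O[Si](CC)(CC)CC)C(=C)CO | intermediate
37 | 2-substituted propenal from oxidation of the primary alcohol of 36 (not isolated) | O[C@H]1/C=C(\C)CC/C=C(/C)[C@@H](O[Si](C)(C)C(C)(C)C)[C@H](OCc2ccc(OC)cc2)[C@@]1(O[Si](CC)(CC)CC)C(=C)C=O | intermediate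
38 | 12,6-lactol of 37, C12 epimers (not isolated) | C=C1C(O)O[C@H]2/C=C(\C)CC/C=C(/C)[C@@H](O[Si](C)(C)C(C)(C)C)[C@H](OCc3ccc(OC)cc3)[C@@]12O[Si](CC)(CC)CC | intermediate
39 | (6S,7R,8S,9R)-9-[(tert-butyldimethylsilyl)oxy]-8-[(4-methoxybenzyl)oxy]-7-[(triethylsilyl)oxy]germacra-1(10)Z,4E,11(13)-trien-12,6-olide | C=C1C(=O)O[C@H]2/C=C(\C)CC/C=C(/C)[C@@H](O[Si](C)(C)C(C)(C)C)[C@H](OCc3ccc(OC)cc3)[C@@]12O[Si](CC)(CC)CC | intermediate
40 | (6S,7S,8S,9R)-9-[(tert-butyldimethylsilyl)oxy]-8-hydroxy-7-[(triethylsilyl)oxy]germacra-1(10)Z,4E,11(13)-trien-12,6-olide | C=C1C(=O)O[C@H]2/C=C(\C)CC/C=C(/C)[C@@H](O[Si](C)(C)C(C)(C)C)[C@H](O)[C@@]12O[Si](CC)(CC)CC | intermediate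
41 | 3-methylbut-2-enoyl chloride | CC(C)=CC(Cl)=O | starting material
42 | (6S,7R,8S,9R)-9-[(tert-butyldimethylsilyl)oxy]-8-[(3-methylbut-2-enoyl)oxy]-7-[(triethylsilyl)oxy]germacra-1(10)Z,4E,11(13)-trien-12,6-olide | C=C1C(=O)O[C@H]2/C=C(\C)CC/C=C(/C)[C@@H](O[Si](C)(C)C(C)(C)C)[C@H](OC(=O)C=C(C)C)[C@@]12O[Si](CC)(CC)CC | intermediate
43 | (6S,7R,8S,9R)-7,9-dihydroxy-8-[(3-methylbut-2-enoyl)oxy]germacra-1(10)Z,4E,11(13)-trien-12,6-olide (CNP0255427.1) | C=C1C(=O)O[C@H]2/C=C(\C)CC/C=C(/C)[C@@H](O)[C@H](OC(=O)C=C(C)C)[C@@]12O | target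

## Step count and risks

Total step count: 28. Longest linear sequence: 24 steps (steps 1–10, 14–18, 20–28).

Steps most likely to fail:

**Step 23 (closure of ring A).** The C6 configuration rests on a conformational argument, and the simple acyclic Felkin–Anh model would favour the other epimer, so this is the least secure stereocentre. The fallback sets out from 33 and comes back at 35. If the same chromium/nickel closure gives mainly the 6R alcohol F1, that material is oxidised with Dess–Martin periodinane to the macrocyclic enone F2. 1,2‑Reduction (NaBH4, CeCl3·7H2O, MeOH, −78 °C) then brings hydride in along the trajectory that the alkenyl carbon used, which gives the 6S alcohol 35, so C6 is set by redox inversion and not by the C–C bond formation.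

**Step 14 (Z‑selective Wittig on ketone 13).** The basic ylide may enolise the methyl ketone, expel the β‑PMB‑oxy group or give an insufficient Z/E ratio. The fallback sets out from 16 and 8 and comes back at 20, forming the C9–C10 bond instead of the C1=C10 bond.
- Alcohol 16 is treated with t‑BuLi (3.1 equiv, Et2O, −78 °C) and Me3SiCl, then K2CO3/MeOH, to give the vinylsilane alcohol F3, in which the silyl group masks the future C5 iodide.
- Dess–Martin oxidation gives the aldehyde F4.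
- Z‑selective iodo‑olefination with Ph3P=C(I)CH3 (from ethyltriphenylphosphonium iodide, n‑BuLi, I2, NaN(SiMe3)2; THF, −78 °C) gives the (Z)‑alkenyl iodide F5.
- Iodine–lithium exchange (t‑BuLi) and MgBr2·OEt2 give the alkenylmagnesium bromide F6.
- F6 adds to aldehyde 8 under the chelate control of step 8 to give the allylic alcohol F7, with C9 syn to C8.
- TBSOTf/2,6‑lutidine gives the silyl ether F8.
- ipso‑Iododesilylation (N‑iodosuccinimide, MeCN/ClCH2CN, 0 °C) returns 20.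

**Step 20 (branched alkenyl Grignard on the hindered keto‑dithiane 26).** The addition may stall or lose chelate control. The fallback sets out from 26 and comes back at 39, using a slim alkynyl nucleophile and building the lactone by carbonylation.
- Me3SiC≡CMgBr with MgBr2·OEt2 (CH2Cl2, −78 °C) adds under the same Cram chelate to give the propargylic alcohol F9.
- Et3SiOTf/2,6‑lutidine gives the silyl ether F10.
- MeI/CaCO3 in aqueous MeCN gives the aldehyde F11.
- CrCl2/NiCl2 closure as in step 23 gives the macrocyclic alkynyl alcohol F12.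
- K2CO3/MeOH removes the C‑silyl group to give the terminal alkyne F13.
- Palladium‑catalysed cyclocarbonylation of the homopropargylic C6 alcohol (PdCl2 cat., thiourea, CO 1 atm, acetone, 50 °C) forms the α‑methylene lactone 39 directly.

## Further compounds

F1 | step 23 | (1R,2E,6Z,8R,9S,10R)-8-[(tert-butyldimethylsilyl)oxy]-9-[(4-methoxybenzyl)oxy]-3,7-dimethyl-10-[(triethylsilyl)oxy]-10-{3-[(triethylsilyl)oxy]prop-1-en-2-yl}cyclodeca-2,6-dien-1-ol (C6 epimer of 35) | O[C@@H]1/C=C(\C)CC/C=C(/C)[C@@H](O[Si](C)(C)C(C)(C)C)[C@H](OCc2ccc(OC)cc2)[C@@]1(O[Si](CC)(CC)CC)C(=C)CO[Si](CC)(CC)CC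
F2 | step 23 | (2E,6Z,8R,9S,10S)-8-[(tert-butyldimethylsilyl)oxy]-9-[(4-methoxybenzyl)oxy]-3,7-dimethyl-10-[(triethylsilyl)oxy]-10-{3-[(triethylsilyl)oxy]prop-1-en-2-yl}cyclodeca-2,6-dien-1-one | O=C1/C=C(\C)CC/C=C(/C)[C@@H](O[Si](C)(C)C(C)(C)C)[C@H](OCc2ccc(OC)cc2)[C@@]1(O[Si](CC)(CC)CC)C(=C)CO[Si](CC)(CC)CC
F3 | step 14 | (E)-4-methyl-5-(trimethylsilyl)pent-4-en-1-ol | C[Si](C)(C)/C=C(\C)CCCO
F4 | step 14 | (E)-4-methyl-5-(trimethylsilyl)pent-4-enal | C[Si](C)(C)/C=C(\C)CCC=O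
F5 | step 14 | [(1E,5Z)-6-iodo-2-methylhepta-1,5-dien-1-yl]trimethylsilane | C[Si](C)(C)/C=C(\C)CC/C=C(/C)I
F6 | step 14 | [(2Z,6E)-6-methyl-7-(trimethylsilyl)hepta-2,6-dien-2-yl]magnesium bromide | C[Si](C)(C)/C=C(\C)CC/C=C(/C)[Mg]Br
F7 | step 14 | (2R,3R,4Z,8E)-2-[(4-methoxybenzyl)oxy]-4,8-dimethyl-9-(trimethylsilyl)-1-(trityloxy)nona-4,8-dien-3-ol | C[Si](C)(C)/C=C(\C)CC/C=C(/C)[C@@H](O)[C@H](OCc1ccc(OC)cc1)COC(c1ccccc1)(c1ccccc1)c1ccccc1
F8 | step 14 | tert-butyldimethylsilyl ether of F7 (9-trimethylsilyl analogue of 20) | C[Si](C)(C)/C=C(\C)CC/C=C(/C)[C@@H](O[Si](C)(C)C(C)(C)C)[C@H](OCc1ccc(OC)cc1)COC(c1ccccc1)(c1ccccc1)c1ccccc1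
F9 | step 20 | tertiary propargylic alcohol from 26: C7 carries OH, 1,3-dithian-2-yl and (trimethylsilyl)ethynyl; C7 configured as in 31 | I/C=C(\C)CC/C=C(/C)[C@@H](O[Si](C)(C)C(C)(C)C)[C@H](OCc1ccc(OC)cc1)[C@@](O)(C#C[Si](C)(C)C)C1SCCCS1
F10 | step 20 | 7-O-triethylsilyl ether of F9 | I/C=C(\C)CC/C=C(/C)[C@@H](O[Si](C)(C)C(C)(C)C)[C@H](OCc1ccc(OC)cc1)[C@@](O[Si](CC)(CC)CC)(C#C[Si](C)(C)C)C1SCCCS1
F11 | step 20 | C6 aldehyde from F10 (alkynyl analogue of 33) | I/C=C(\C)CC/C=C(/C)[C@@H](O[Si](C)(C)C(C)(C)C)[C@H](OCc1ccc(OC)cc1)[C@@](O[Si](CC)(CC)CC)(C#C[Si](C)(C)C)C=O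
F12 | step 20 | (1S,2E,6Z,8R,9S,10R)-8-[(tert-butyldimethylsilyl)oxy]-9-[(4-methoxybenzyl)oxy]-3,7-dimethyl-10-[(triethylsilyl)oxy]-10-[(trimethylsilyl)ethynyl]cyclodeca-2,6-dien-1-ol | O[C@H]1/C=C(\C)CC/C=C(/C)[C@@H](O[Si](C)(C)C(C)(C)C)[C@H](OCc2ccc(OC)cc2)[C@@]1(O[Si](CC)(CC)CC)C#C[Si](C)(C)C
F13 | step 20 | (1S,2E,6Z,8R,9S,10R)-8-[(tert-butyldimethylsilyl)oxy]-10-ethynyl-9-[(4-methoxybenzyl)oxy]-3,7-dimethyl-10-[(triethylsilyl)oxy]cyclodeca-2,6-dien-1-ol | O[C@H]1/C=C(\C)CC/C=C(/C)[C@@H](O[Si](C)(C)C(C)(C)C)[C@H](OCc2ccc(OC)cc2)[C@@]1(O[Si](CC)(CC)CC)C#C
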